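**Plan**

- Retrosynthesis: ring C is opened at the aryl ether bond O1–C8a to an open-chain (S)-β-hydroxy ketone carrying fluorine on C8a. This is cut at C2–C3 (aldol) into 2-fluoro-4,6-dimethoxyacetophenone and 2,3,4-trimethoxybenzaldehyde, and the ketone at C4–C4a (acylation of 1-fluoro-3,5-dimethoxybenzene).
- Forward: ring A is acetylated, the chain is joined to the ring B aldehyde by an asymmetric aldol addition, and ring C is closed last by O1–C8a bond formation.
- Enabling feature: C8a is ortho to the C4 ketone on C4a, so a C8a–F bond is a vinylogous acyl fluoride. The methoxy groups on C5 and C7 are meta to C8a and do not deactivate it, and the C2 oxygen reaches C8a through a six-membered ring.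
- Stereochemistry: the single stereocentre (C2, S) is set by catalyst control in the aldol step. The ring closure makes the O–aryl bond and leaves the C2–O bond untouched, so the configuration is carried through unchanged.

Key step: step 4

Assumption: in the SiCl4/bisphosphoramide aldol (catalyst: two N,N'-dimethyl-1,1'-binaphthyl-2,2'-diamine phosphoramide units joined by an N,N'-dimethylpentane-1,5-diamine tether) the (R,R)-catalyst is taken to direct addition to the Re face of aromatic aldehydes, so the (S,S)-catalyst is specified for Si-face addition; this sense is recalled, not certain, and would be checked on 6 by Mosher ester analysis before step 4, the mirror-image catalyst being used if needed.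

Step 1
Reactants: 1 1-fluoro-3,5-dimethoxybenzene
Product: 2 1-(2-fluoro-4,6-dimethoxyphenyl)ethan-1-one
Conditions: Ac2O (1.5 equiv), Sc(OTf)3 (10 mol %), MeNO2, 50 °C
Reagents that add atoms: acetic anhydride CC(=O)OC(C)=O
Why: Catalytic Friedel–Crafts acylation, in which the acylium ion should attack one of the two equivalent carbons of 1 that are ortho to fluorine and para to a methoxy group in preference to the more crowded carbon flanked by both methoxy groups (the usual outcome for 5-substituted 1,3-dimethoxybenzenes), while the catalytic triflate avoids the cleavage of the ortho methoxy group that stoichiometric AlCl3 can cause.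

Step 2
Reactants: 2 1-(2-fluoro-4,6-dimethoxyphenyl)ethan-1-one
Product: 3 {[1-(2-fluoro-4,6-dimethoxyphenyl)ethenyl]oxy}trimethylsilane
Conditions: Me3SiOTf (1.2 equiv), Et3N (1.5 equiv), CH2Cl2, 0 °C
Reagents that add atoms: trimethylsilyl trifluoromethanesulfonate C[Si](C)(C)OS(=O)(=O)C(F)(F)F
Why: Soft enolisation of a methyl ketone (silyl triflate and tertiary amine) gives the only possible silyl enol ether without a strong base, so the aryl C–F bond and the methoxy groups are not touched.

Step 3
Reactants: 3 {[1-(2-fluoro-4,6-dimethoxyphenyl)ethenyl]oxy}trimethylsilane, 4 2,3,4-trimethoxybenzaldehyde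
Product: 6 (3S)-1-(2-fluoro-4,6-dimethoxyphenyl)-3-hydroxy-3-(2,3,4-trimethoxyphenyl)propan-1-one, via trichlorosilyl ether 5 (not isolated)
Conditions: SiCl4 (1.5 equiv), (S,S)-bisphosphoramide (5 mol %), i-Pr2NEt (10 mol %), CH2Cl2, −78 °C; then pH 7 phosphate buffer, 0 °C
Reagents that add atoms: silicon tetrachloride Cl[Si](Cl)(Cl)Cl (its SiCl3 group stays only in intermediate 5)
Why: Lewis-base-catalysed Mukaiyama aldol addition mediated by SiCl4, in which the chiral bisphosphoramide-bound trichlorosilyl cation binds aldehyde 4 and exposes its Si face, enol ether 3 adds through an open transition state to set the carbinol carbon (the future C2) as S, and the adduct is held as trichlorosilyl ether 5, which cannot revert by retro-aldol cleavage, until the buffered quench.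

Step 4
Reactants: 6 (3S)-1-(2-fluoro-4,6-dimethoxyphenyl)-3-hydroxy-3-(2,3,4-trimethoxyphenyl)propan-1-one
Product: 8 (2S)-5,7-dimethoxy-2-(2,3,4-trimethoxyphenyl)-2,3-dihydro-4H-chromen-4-one, via potassium alkoxide 7 (not isolated)
Conditions: KN(SiMe3)2 (1.0 equiv, slow addition), 18-crown-6 (1.0 equiv), THF (0.02 M), −78 to −30 °C; AcOH quench at −30 °C
Reagents that add atoms: potassium bis(trimethylsilyl)amide C[Si](C)(C)[N-][Si](C)(C)C.[K+] (its potassium stays only in intermediate 7)
Why: Deprotonation gives alkoxide 7, whose oxygen adds to C8a (the carbon bearing fluorine) to give a Meisenheimer adduct in which the negative charge is taken up by the C4 carbonyl as an enolate, and loss of fluoride restores ring A (addition–elimination, SNAr). The closest known reaction type is the intramolecular O-arylation of ortho-fluoroaryl ketones by a tethered oxygen nucleophile, as used for chromones and xanthones. Ring C (six-membered) is closed by attack of the tethered oxygen on a trigonal ring carbon, formally a 6-endo-trig addition to the C4a=C8a bond of the O=C4–C4a=C8a–F unit followed by elimination. No stereocentre is created: C2 was set in step 3 and should keep its S configuration because the C2–O bond is a spectator and the short, cold, base-limited contact is meant to avoid the two racemising paths (retro-aldol of 7 and base-induced opening of ring C in 8). The step needs site selectivity (C8a–F over C5–OMe, both ortho to the ketone) and chemoselectivity (substitution over retro-aldol cleavage and E1cB dehydration); fluorine secures the first because it lowers the barrier of the addition step far more than methoxy does, and the second is served by the C5 and C7 methoxy groups being meta to C8a, by the crown-complexed potassium ion that cannot hold the alkoxide in a chelate with the carbonyl oxygen away from C8a, and by O–H deprotonation at −78 °C being much faster than enolate formation.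

**Compound list**

1 | 1-fluoro-3,5-dimethoxybenzene | COc1cc(F)cc(OC)c1 | starting material
2 | 1-(2-fluoro-4,6-dimethoxyphenyl)ethan-1-one | CC(=O)c1c(F)cc(OC)cc1OC | intermediate
3 | {[1-(2-fluoro-4,6-dimethoxyphenyl)ethenyl]oxy}trimethylsilane | C=C(O[Si](C)(C)C)c1c(F)cc(OC)cc1OC | intermediate
4 | 2,3,4-trimethoxybenzaldehyde | COc1ccc(C=O)c(OC)c1OC | starting material
5 | (3S)-1-(2-fluoro-4,6-dimethoxyphenyl)-3-[(trichlorosilyl)oxy]-3-(2,3,4-trimethoxyphenyl)propan-1-one | COc1cc(F)c(C(=O)C[C@H](O[Si](Cl)(Cl)Cl)c2ccc(OC)c(OC)c2OC)c(OC)c1 | intermediate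
6 | (3S)-1-(2-fluoro-4,6-dimethoxyphenyl)-3-hydroxy-3-(2,3,4-trimethoxyphenyl)propan-1-one | COc1cc(F)c(C(=O)C[C@H](O)c2ccc(OC)c(OC)c2OC)c(OC)c1 | intermediate
7 | potassium (1S)-3-(2-fluoro-4,6-dimethoxyphenyl)-3-oxo-1-(2,3,4-trimethoxyphenyl)propan-1-olate | COc1cc(F)c(C(=O)C[C@H]([O-])c2ccc(OC)c(OC)c2OC)c(OC)c1.[K+] | intermediate
8 | (2S)-5,7-dimethoxy-2-(2,3,4-trimethoxyphenyl)-2,3-dihydro-4H-chromen-4-one | COc1cc(OC)c2c(c1)O[C@H](c1ccc(OC)c(OC)c1OC)CC2=O | target

Total step count: 4
Longest linear sequence: 4 steps (1 → 2 → 3 → 6 → 8; aldehyde 4 enters in step 3)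

**Steps most likely to fail**

Step 4 (key step). Retro-aldol cleavage or E1cB dehydration of alkoxide 7 may compete with the substitution, costing material or eroding the C2 configuration through cleavage and re-addition; excess base may also open ring C of 8. The fallback sets out from 6 and returns at 8, and takes the carbonyl out of play before the ring is closed. Reduction of 6 with LiBH4 in THF at 0 °C should give (3S)-1-(2-fluoro-4,6-dimethoxyphenyl)-3-(2,3,4-trimethoxyphenyl)propane-1,3-diol F1 (both C1 epimers, both usable), which can neither cleave by retro-aldol nor dehydrate by E1cB. KOt-Bu (2.5 equiv) in DMSO at 70 °C should then close ring C by substitution of fluoride on the now unactivated ring, a known closure of 3-(2-fluoroaryl)propan-1-ols to chromans, helped here by the two meta methoxy groups. This gives (2S)-5,7-dimethoxy-2-(2,3,4-trimethoxyphenyl)-3,4-dihydro-2H-chromen-4-ol F2 (both C4 epimers). Oxidation of the C4 alcohol with Dess–Martin periodinane and NaHCO3 in CH2Cl2 returns to 8.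

Step 3. Facial selectivity may be poor because both partners are ortho-substituted (or the sense may be opposite to that assumed), and 3 may be protodesilylated before it adds. The fallback sets out from 2 and 4 and returns at 6, and sets the stereocentre by epoxidation instead of by C–C bond formation. Claisen–Schmidt condensation (KOH, EtOH, 0 °C to rt) should give (2E)-1-(2-fluoro-4,6-dimethoxyphenyl)-3-(2,3,4-trimethoxyphenyl)prop-2-en-1-one F3. Juliá–Colonna epoxidation with poly-D-leucine, urea–H2O2 and DBU in THF should give (2-fluoro-4,6-dimethoxyphenyl)[(2S,3R)-3-(2,3,4-trimethoxyphenyl)oxiran-2-yl]methanone F4; the D-polymer is chosen because the L-polymer is known to give (2R,3S)-epoxides from chalcones. Reductive opening of the Cα–O bond with SmI2 (2.2 equiv) in THF–MeOH at −90 °C leaves the benzylic C–O bond and its configuration untouched and returns to 6.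

Step 1. Acylation may occur partly at the carbon between the two methoxy groups, or the catalytic cycle may stall because the product ketone binds the catalyst. The fallback sets out from 1 and returns at 2, and uses a bulkier, stoichiometric electrophile. Vilsmeier–Haack formylation (POCl3, DMF, 0 to 60 °C) should give 2-fluoro-4,6-dimethoxybenzaldehyde F5, separable from its isomer by crystallisation. Addition of MeMgBr in THF at 0 °C should give 1-(2-fluoro-4,6-dimethoxyphenyl)ethan-1-ol F6, and oxidation with MnO2 in CH2Cl2 returns to 2.

Further compounds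
F1 | step 4 | (3S)-1-(2-fluoro-4,6-dimethoxyphenyl)-3-(2,3,4-trimethoxyphenyl)propane-1,3-diol (both C1 epimers) | COc1cc(F)c(C(O)C[C@H](O)c2ccc(OC)c(OC)c2OC)c(OC)c1
F2 | step 4 | (2S)-5,7-dimethoxy-2-(2,3,4-trimethoxyphenyl)-3,4-dihydro-2H-chromen-4-ol (both C4 epimers) | COc1cc(OC)c2c(c1)O[C@H](c1ccc(OC)c(OC)c1OC)CC2O
F3 | step 3 | (2E)-1-(2-fluoro-4,6-dimethoxyphenyl)-3-(2,3,4-trimethoxyphenyl)prop-2-en-1-one | COc1cc(F)c(C(=O)/C=C/c2ccc(OC)c(OC)c2OC)c(OC)c1
F4 | step 3 | (2-fluoro-4,6-dimethoxyphenyl)[(2S,3R)-3-(2,3,4-trimethoxyphenyl)oxiran-2-yl]methanone | O1[C@H](c2ccc(OC)c(OC)c2OC)[C@H]1C(=O)c1c(F)cc(OC)cc1OC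
F5 | step 1 | 2-fluoro-4,6-dimethoxybenzaldehyde | COc1cc(F)c(C=O)c(OC)c1
F6 | step 1 | 1-(2-fluoro-4,6-dimethoxyphenyl)ethan-1-ol (racemic) | CC(O)c1c(F)cc(OC)cc1OC
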